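**Plan**
Numbering: lactone bicycle O1, C2(=O), C3, C3a, O4, C5, C6, C6a; benzylic carbon C7. In this cis-fused furo[3,2-b]furan-2-one the lactone carbons C2 and C3 hang on the neighbouring tetrahydrofuran carbons C6a and C3a (C3a is the ether carbon), the imprint of a ketene on the C3a=C6a bond of a 2,3-dihydrofuran.
Retrosynthetic cuts, in order: C7–OAr (Mitsunobu), O1–C6a (Baeyer–Villiger), C3–C3a with C2–C6a (dichloroketene [2+2]), O4–C3a (alkynol cycloisomerisation), C5–C6 (propargylation).
Forward: the chain C7–C5–C6–C6a–C3a is built from a mandelaldehyde, the dihydrofuran ring is closed, the cyclobutanone is fused on and expanded to the γ-lactone, and the flavanone is attached last.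
Stereochemistry: C7 from methyl (R)-mandelate (carried as R, inverted to S in the final etherification); C5 by Felkin–Anh addition; C3a and C6a by suprafacial ketene addition anti to the C5 side chain, then retentive migration; flavanone C2 from (2S)-pinocembrin.

Key step: step 5

Assumption: methyl (R)-mandelate and (2S)-pinocembrin are bought enantiopure, and the hydrogen-bonded 5-OH of the flavanone is taken to be inert in the Mitsunobu step, so no phenol protection is planned.

**Route**

Step 1
Reactants: 1 methyl (R)-mandelate
Product: 2 methyl (2R)-2-[(tert-butyldimethylsilyl)oxy]-2-phenylacetate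
Conditions: TBSCl, imidazole, DMF, rt
Reagents that add atoms: tert-butyldimethylsilyl chloride, CC(C)(C)[Si](C)(C)Cl
Why: Imidazole-promoted silylation of a secondary α-hydroxy ester touches no stereocentre and installs the bulky, non-chelating ether that later steers both the carbonyl addition and the ketene approach.

Step 2
Reactants: 2 methyl (2R)-2-[(tert-butyldimethylsilyl)oxy]-2-phenylacetate
Product: 3 (2R)-2-[(tert-butyldimethylsilyl)oxy]-2-phenylacetaldehyde
Conditions: iBu2AlH (DIBAL-H), CH2Cl2, −78 °C; aq. potassium sodium tartrate work-up; used crude at once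
Reagents that add atoms: none
Why: Partial ester reduction with DIBAL-H stops at the aluminium hemiacetal at −78 °C, and immediate use of the crude α-silyloxy aldehyde should keep the labile C7 centre from epimerising.

Step 3
Reactants: 3 (2R)-2-[(tert-butyldimethylsilyl)oxy]-2-phenylacetaldehyde; 4 propargyl bromide
Product: 6 (1R,2S)-1-[(tert-butyldimethylsilyl)oxy]-1-phenylpent-4-yn-2-ol, via allenylzinc bromide 5 (not isolated)
Conditions: Zn dust, 4, THF, 0 °C; then 3, −78 to 0 °C; aq. NH4Cl
Reagents that add atoms: none
Why: Barbier-type zinc propargylation through the allenylzinc (SE2′) gives the homopropargylic alcohol, and with the non-chelating OTBS group the Felkin–Anh approach should set the new C5 carbinol anti to C7 (5S), the minor syn epimer being removed by chromatography.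

Step 4
Reactants: 6 (1R,2S)-1-[(tert-butyldimethylsilyl)oxy]-1-phenylpent-4-yn-2-ol
Product: 7 (2S)-2-[(R)-[(tert-butyldimethylsilyl)oxy](phenyl)methyl]-2,3-dihydrofuran
Conditions: Mo(CO)6 (25 mol%), Et3N, Et2O, hν (350 nm), then 6, rt
Reagents that add atoms: none
Why: Alkynol endo-cycloisomerisation catalysed by a group 6 carbonyl proceeds through a metal vinylidene whose α-carbon (C3a) is attacked by the C5 hydroxyl, giving the 2,3-dihydrofuran after protodemetalation; the C5–O bond is never broken, so C5 stays S.

Step 5
Reactants: 7 (2S)-2-[(R)-[(tert-butyldimethylsilyl)oxy](phenyl)methyl]-2,3-dihydrofuran; 8 trichloroacetyl chloride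
Product: 10 (1S,3S,5R)-3-[(R)-[(tert-butyldimethylsilyl)oxy](phenyl)methyl]-7,7-dichloro-2-oxabicyclo[3.2.0]heptan-6-one (cis-fused; CCl2 on the oxygen-bearing bridgehead C3a, C=O on C6a; side chain on the face opposite the four-membered ring), via dichloroketene 9 (not isolated)
Conditions: Zn–Cu couple, Et2O/DME, 0 °C to rt, slow addition of 8
Reagents that add atoms: none
Why: Dichloroketene, released from 8 by zinc dechlorination, adds to the electron-rich enol ether in a concerted but asynchronous [π2s+π2a] cycloaddition in which its electrophilic carbonyl carbon bonds to the nucleophilic β-carbon C6a and its CCl2 carbon to the oxygen-bearing C3a. The closest known reaction type is the dichloroketene cycloaddition to 2,3-dihydrofuran, dihydropyran and glycals, which shows this regiochemistry. The cyclobutanone ring is closed by the two new bonds C2–C6a and C3–C3a in one intermolecular [2+2] event that is suprafacial on the alkene, so the ring fusion must be cis. The new stereocentres C3a and C6a are controlled by the existing C5 centre, the ketene approaching the face of the almost planar dihydrofuran opposite the bulky CH(OTBS)Ph group. The step therefore needs facial selectivity, secured by the size of the silyloxybenzyl substituent next to the ring oxygen, and regioselectivity, secured by the polarisation of the enol ether; DME ties up ZnCl2 so that the acid-labile enol ether and silyl ether should survive.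

Step 6
Reactants: 10 the dichlorocyclobutanone
Product: 11 (1R,3S,5R)-3-[(R)-[(tert-butyldimethylsilyl)oxy](phenyl)methyl]-2-oxabicyclo[3.2.0]heptan-6-one
Conditions: Zn dust, AcOH, rt
Reagents that add atoms: none
Why: Reductive dechlorination of an α,α-dichlorocyclobutanone by zinc in acetic acid is the standard sequel to ketene cycloadditions; no stereocentre is affected and the TBS ether should tolerate the short exposure to AcOH.

Step 7
Reactants: 11 the cyclobutanone
Product: 12 (3aR,5S,6aR)-5-[(R)-[(tert-butyldimethylsilyl)oxy](phenyl)methyl]tetrahydrofuro[3,2-b]furan-2(3H)-one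
Conditions: 30% aq. H2O2, AcOH, 0 °C to rt
Reagents that add atoms: hydrogen peroxide, OO
Why: Baeyer–Villiger oxidation of the strained four-membered ketone is fast, and the more substituted bridgehead carbon C6a should migrate with retention, inserting O1 between C2 and C6a to give the cis-fused γ-lactone.

Step 8
Reactants: 12 the silyl-protected lactone
Product: 13 (3aR,5S,6aR)-5-[(R)-hydroxy(phenyl)methyl]tetrahydrofuro[3,2-b]furan-2(3H)-one
Conditions: HF·pyridine, THF/pyridine, 0 °C to rt
Reagents that add atoms: none
Why: Fluoride-mediated desilylation under buffered, mildly acidic conditions frees the C7 alcohol without opening the γ-lactone or touching any stereocentre.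

Step 9
Reactants: 13 the lactone alcohol; 14 (2S)-pinocembrin
Product: 15 (2S)-5-hydroxy-7-{(S)-[(3aR,5S,6aR)-2-oxohexahydrofuro[3,2-b]furan-5-yl](phenyl)methoxy}-2-phenylchroman-4-one (target)
Conditions: PPh3, DIAD, THF, 0 °C to rt
Reagents that add atoms: none
Why: In this Mitsunobu etherification the phosphonium-activated secondary benzylic alcohol is displaced in an SN2 reaction by the 7-phenoxide of pinocembrin (the more acidic, non-chelated phenol), inverting C7 from R to S, while the near-neutral conditions should spare the lactone and the flavanone C2 centre.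

**Compound list**
1 | methyl (R)-mandelate | O[C@@H](C(=O)OC)c1ccccc1 | starting material
2 | methyl (2R)-2-[(tert-butyldimethylsilyl)oxy]-2-phenylacetate | CC(C)(C)[Si](C)(C)O[C@@H](C(=O)OC)c1ccccc1 | intermediate
3 | (2R)-2-[(tert-butyldimethylsilyl)oxy]-2-phenylacetaldehyde | CC(C)(C)[Si](C)(C)O[C@@H](C=O)c1ccccc1 | intermediate
4 | propargyl bromide | C#CCBr | starting material
5 | allenylzinc bromide | C=C=C[Zn]Br | intermediate
6 | (1R,2S)-1-[(tert-butyldimethylsilyl)oxy]-1-phenylpent-4-yn-2-ol | CC(C)(C)[Si](C)(C)O[C@@H]([C@@H](O)CC#C)c1ccccc1 | intermediate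
7 | (2S)-2-[(R)-[(tert-butyldimethylsilyl)oxy](phenyl)methyl]-2,3-dihydrofuran | CC(C)(C)[Si](C)(C)O[C@@H]([C@@H]1CC=CO1)c1ccccc1 | intermediate
8 | trichloroacetyl chloride | O=C(Cl)C(Cl)(Cl)Cl | starting material
9 | dichloroketene | O=C=C(Cl)Cl | intermediate
10 | (1S,3S,5R)-3-[(R)-[(tert-butyldimethylsilyl)oxy](phenyl)methyl]-7,7-dichloro-2-oxabicyclo[3.2.0]heptan-6-one | O=C1C(Cl)(Cl)[C@H]2O[C@H]([C@H](O[Si](C)(C)C(C)(C)C)c3ccccc3)C[C@@H]12 | intermediate
11 | (1R,3S,5R)-3-[(R)-[(tert-butyldimethylsilyl)oxy](phenyl)methyl]-2-oxabicyclo[3.2.0]heptan-6-one | O=C1C[C@H]2O[C@H]([C@H](O[Si](C)(C)C(C)(C)C)c3ccccc3)C[C@@H]12 | intermediate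
12 | (3aR,5S,6aR)-5-[(R)-[(tert-butyldimethylsilyl)oxy](phenyl)methyl]tetrahydrofuro[3,2-b]furan-2(3H)-one | O=C1C[C@H]2O[C@H]([C@H](O[Si](C)(C)C(C)(C)C)c3ccccc3)C[C@H]2O1 | intermediate
13 | (3aR,5S,6aR)-5-[(R)-hydroxy(phenyl)methyl]tetrahydrofuro[3,2-b]furan-2(3H)-one | O=C1C[C@H]2O[C@H]([C@H](O)c3ccccc3)C[C@H]2O1 | intermediate
14 | (2S)-pinocembrin, (2S)-5,7-dihydroxy-2-phenylchroman-4-one | Oc1cc(O)c2c(c1)O[C@H](c1ccccc1)CC2=O | starting material
15 | (2S)-5-hydroxy-7-{(S)-[(3aR,5S,6aR)-2-oxohexahydrofuro[3,2-b]furan-5-yl](phenyl)methoxy}-2-phenylchroman-4-one | O=C1C[C@H]2O[C@H]([C@@H](Oc3cc(O)c4c(c3)O[C@H](c3ccccc3)CC4=O)c3ccccc3)C[C@H]2O1 | target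

**Count**
Total steps: 9. Longest linear sequence: 9 steps (1 to 15); 4, 8 and 14 enter as convergent inputs.

**Steps most likely to fail**

1. Step 5. The side chain on C5 is two ring atoms away from C6a, so the ketene may not discriminate the two faces well enough; ZnCl2 may also oligomerise the enol ether before it is trapped. Fallback, setting out from aldehyde 3 and coming back at lactone 12 (it by-passes steps 3 to 7):
   - A Mukaiyama aldol addition of 2-(trimethylsilyloxy)buta-1,3-diene to 3 (BF3·OEt2, CH2Cl2, −78 °C; Felkin–Anh, 1,2-anti) should give the β-hydroxy enone (5S,6R)-6-[(tert-butyldimethylsilyl)oxy]-5-hydroxy-6-phenylhex-1-en-3-one F1.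
   - Narasaka–Prasad reduction (Et2BOMe, NaBH4, THF/MeOH, −78 °C) should give the syn-1,3-diol (3R,5S,6R)-6-[(tert-butyldimethylsilyl)oxy]-6-phenylhex-1-ene-3,5-diol F2.
   - Oxycarbonylation catalysed by divalent palladium (PdCl2 cat., CuCl2, NaOAc, AcOH, CO 1 atm, rt) should then give 12: the C5 hydroxyl adds to C3a, CO inserts at C3 and the C6a hydroxyl closes the lactone.
   - Here C6a is set by the hydride reduction and C3a by the cis fusion that lactonisation demands, so no facial choice on a ring is needed.

2. Step 9. Displacement at the hindered, oxygen-flanked benzylic carbon may be slow, so the activated alcohol may ionise or be captured by the ring oxygen or the reduced azo reagent, eroding inversion and conversion. Fallback, setting out from alcohol 13 and coming back at target 15: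
   - Mesylation (MsCl, Et3N, CH2Cl2, −20 °C; retention) should give the methanesulfonate (R)-[(3aR,5S,6aR)-2-oxohexahydrofuro[3,2-b]furan-5-yl](phenyl)methyl methanesulfonate F3.
   - Pre-formed 7-phenoxide of 14 (K2CO3, 1 equiv, DMF, 0 °C to rt) should displace it bimolecularly with inversion to give 15.
   - The weak base and low temperature are meant to hold back flavanone ring-opening (racemisation at C2) and lactone cleavage.

3. Step 3. Face selection in the zinc addition may be modest, leaving much of the material as the syn epimer, and the aldehyde may partly epimerise before it reacts. Fallback, setting out from aldehyde 3 and coming back at alkynol 6: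
   - The zinc addition is run as before and the syn epimer (1R,2R)-1-[(tert-butyldimethylsilyl)oxy]-1-phenylpent-4-yn-2-ol F4 is collected.
   - Mitsunobu inversion with 4-nitrobenzoic acid (PPh3, DIAD, toluene, 0 °C to rt) should give (1R,2S)-1-[(tert-butyldimethylsilyl)oxy]-1-phenylpent-4-yn-2-yl 4-nitrobenzoate F5.
   - Brief cold methanolysis (K2CO3, MeOH, 0 °C) should release 6.
   - Both epimers then converge, and C5 is fixed by SN2 inversion instead of by face selection.

**Further compounds**
F1 | step 5 | (5S,6R)-6-[(tert-butyldimethylsilyl)oxy]-5-hydroxy-6-phenylhex-1-en-3-one | C=CC(=O)C[C@H](O)[C@H](O[Si](C)(C)C(C)(C)C)c1ccccc1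
F2 | step 5 | (3R,5S,6R)-6-[(tert-butyldimethylsilyl)oxy]-6-phenylhex-1-ene-3,5-diol | C=C[C@H](O)C[C@H](O)[C@H](O[Si](C)(C)C(C)(C)C)c1ccccc1
F3 | step 9 | (R)-[(3aR,5S,6aR)-2-oxohexahydrofuro[3,2-b]furan-5-yl](phenyl)methyl methanesulfonate | O=C1C[C@H]2O[C@H]([C@H](OS(C)(=O)=O)c3ccccc3)C[C@H]2O1
F4 | step 3 | (1R,2R)-1-[(tert-butyldimethylsilyl)oxy]-1-phenylpent-4-yn-2-ol | CC(C)(C)[Si](C)(C)O[C@@H]([C@H](O)CC#C)c1ccccc1
F5 | step 3 | (1R,2S)-1-[(tert-butyldimethylsilyl)oxy]-1-phenylpent-4-yn-2-yl 4-nitrobenzoate | CC(C)(C)[Si](C)(C)O[C@@H]([C@@H](OC(=O)c2ccc(cc2)[N+](=O)[O-])CC#C)c1ccccc1
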